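## The problem

The target is a longipinane: a cyclobutane (C1, C2, C8, C7) whose 1,3-carbons C1/C8 are spanned by the enone bridge C11(=O)–C10=C9(CH3) and whose other 1,3-carbons C2/C7 are spanned by the four-carbon bridge C3–C4–C5–C6. This gives a bicyclo[3.1.1]heptenone fused to a seven-membered ring. All four cyclobutane carbons are stereogenic and C2 is quaternary. Once the tricycle exists, C1, C2, C7 and C8 are locked to one another, and C2 carries its methyl group syn to the enone bridge. The two carbinol carbons C3 and C5 lie in what would be a mirror plane of the cage were it not for the difference between the C11 carbonyl and the C9 methyl group. The cage therefore gives almost no facial bias at C3 or C5, so one of them needs reagent control and the other can follow by 1,3-induction. The two different esters must be told apart on an anti-1,3-diol. The methacrylate (polymerisable acceptor) and the enone must be introduced late, and a strained cyclobutane bearing a β-carbonyl pattern rules out harsh acid or base at the end. The feature that opens the synthesis is the pair C2/C1: C2 is quaternary and carries a methyl group and the carbon C3, while C1 is a secondary CH. C2 can therefore be the enolate carbon of a propionate unit hanging on C8 and C1 the sulfonate-bearing carbon of a cyclohexene (C8, C9, C10, C11, C1, C7), the two being 1,3-related across C7.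

## Retrosynthesis

**35 to 32.** The C5–O acyl bond and the C11 carbonyl are removed first, via silyl ether 33 and allylic alcohol 34. Cutting here keeps the methacrylate and the enone out of all carbon–carbon bond formation. Hydroxy isobutyrate 32 has one free hydroxyl and one masked allylic alcohol, so the forward steps only ask for acylation of a hindered alcohol, desilylation and allylic oxidation.

**32 to 29 and 30.** The C3 ester C–O bond and the C5–H bond are cut together (Evans–Tishchenko). Against a plain anti-reduction, which would leave two equally hindered hydroxyls, this cut sets C5 from C3, tells the two oxygens apart and draws the isobutyrate from aldehyde 30. The precursor, β-hydroxy ketone 29, has one stereocenter fewer. The forward reaction must deliver hydride across a seven-membered ring.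

**29 to 27 to 25.** The C3–O bond is cut back to enone 27 (conjugate borylation and oxidation) and the C3=C4 bond to keto aldehyde 25 (aldol condensation closing the seven-membered ring). A direct aldol addition would make the same C3–C4 bond one step sooner but would leave C3 to the unbiased cage. Passing through 27 lets a chiral copper catalyst choose the face. Compound 25 is bicyclic, and its only enolisable position is the methyl ketone.

**25 to 22.** These are functional-group changes only: the C3 aldehyde comes from the ester and the C5 methyl ketone from the vinyl group. The vinyl group is chosen because a ketone on the arm could not survive the ring closure before it; its enolate would close a five-membered ring onto C1. Ester 22 already holds the cage and four of the six stereocenters.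

**22 to 20 (key).** The C1–C2 bond is cut. Cutting C2–C8 or C1–C7 of the cyclobutane instead would require substitution at a carbon next to a quaternary centre or formation of the quaternary centre as the electrophile. Here the quaternary carbon is made as the nucleophile. Mesylate 20 is a monocyclic cyclohexene, and either C2 epimer serves. The forward reaction must alkylate on carbon, invert C1 and place the C2 methyl group syn to the C9–C11 bridge.

**20 to 15 (and 14).** The C2–C8 bond is cut by an Ireland–Claisen transform back to the C10 propionate 15, made from diol 13 and acid chloride 14; hydroxy ester 19 lies between. This cut moves the stereochemical information from the C10 oxygen to C8, puts the side chain on the face of the C7 arm and shifts the alkene to C9=C10, where the target needs it.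

**15 to 12 to 11.** The three hydroxyls of triol 12 are told apart by their environment (C11 silylated, C10 acylated, C1 left free for the mesylate), and 12 is the deprotected form of acetonide 11.

**11 to 7 to 6 to 3 and 4.** The vinyl group is traced to the nitrile of 7 (through lactol 10), and the C9 methyl group to the bromine of 6. The C6–C7 bond is cut to epoxide 3 and nitrile 4. The bromine is kept until after the epoxide has been opened, because it steers the epoxidation to the other alkene and blocks conjugate opening.

**3 to 2 to 1.** Epoxide and acetonide are removed to reach the enantiopure diol 1. Its two oxygens become the C10 oxygen that drives the sigmatropic step and the C11 oxygen that ends as the ketone.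

## Roads not taken

**Alternative 1:** The cut is through C6–C7, C1–C7 and C2–C8 at once, back to acyclic farnesyl diphosphate A1. The forward step is an enzymatic cationic polycyclisation by an α-longipinene synthase, giving α-longipinene A2 with all three rings and the four cage stereocenters in a single operation. In skeletal economy this road is far better than the chosen plan, which needs twelve steps to reach the bicyclic ester 22. Its weakness for this target lies after A2. Three oxygens are missing; the C11 carbonyl can be reached by allylic oxidation, but C3 and C5 are unactivated methylene groups in the same unbiased plane described above. No chemical reagent is expected to distinguish C3, C4 and C5, set the anti relationship and allow two different esters; further tailoring enzymes and a fermentation platform would be required. The chosen plan sets against its greater length that every oxygen is placed by polar bond formation (C11 from 1, C3 and C5 from the carbonyl groups of 25) and that each stereocenter has a named control element.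

**Alternative 2:** The cut is through C8–C9 and C1–C11, back to the prochiral cyclobutanone A3 and crotonoyl chloride A4. The forward step is an amine-mediated α,α′-annulation under control of a chiral secondary amine, giving the bicyclo[3.1.1]heptane-2,6-dione A5. Its merits are real: the cyclobutane is bought rather than made, the bicyclic core appears in two or three steps, and the C11 carbonyl is already in place. It has three weak points. First, the desymmetrisation must fix the quaternary carbon C2, whose two substituents (methyl and silyloxymethyl) are remote from the reacting centres and similar in size. Second, annulations of this kind are established for five- and six-membered ketones, while cyclobutanone enamines tend to ring-open. Third, A5 is a non-enolisable bridged β-diketone prone to retro-Claisen cleavage, yet it must still receive the tertiary C6 arm at C7 with control of configuration, lose the C7 oxygen, gain the C9=C10 alkene and have the seven-membered ring built on it. The chosen plan is longer up to the bicycle, but C7, C8 and C1 come from the epoxide opening and the sigmatropic shift, and C2 is fixed by allylic strain, not by a remote steric difference.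

**Alternative 3:** The cut is through C4–C5 and the C3–O bond, back to aldoxime A6, which already contains the bicyclic enone with a vinyl group on C2. The forward step is oxidation to nitrile oxide A7 and intramolecular dipolar cycloaddition to isoxazoline A8; reductive N–O cleavage would then give the same β-hydroxy ketone pattern as 29. For the late stage this road is as short as the chosen one (three operations against steps 15 to 17) and it forms the carbon–carbon and carbon–oxygen bonds together, which is better than the chosen plan. It has three drawbacks. The cycloaddition must close a bridged seven-membered ring, so dimerisation of A7 competes. The face of the C2 vinyl group that is attacked is again decided by the unbiased cage, so C3 is not controlled. And A6 still needs the cyclobutane with its quaternary C2, a problem this key step does not address. The chosen plan sets against it a catalyst-controlled C3 and a ring closure (aldol condensation) with no competing intermolecular channel, and it solves the cage first.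

Key step: step 12

## Conventions and assumptions

- Locants C1 to C11 are those of the target skeleton (tricyclo[5.4.0.0^{2,8}]undecane numbering) and are used for the same atoms in every intermediate. The β face of the six-membered carbocycle (C1, C7, C8, C9, C10, C11) is the face that carries the two hydroxyls of 1; α is the opposite face.
- Compounds 17 to 21 form as mixtures of C2 epimers. The SMILES show the 2R epimer; both converge in step 12, where C2 becomes planar.
- The ligand antipode written in step 17 is the one assumed to deliver boron to the Re face of C3. If the induction proves opposite, the enantiomeric ligand is used without any other change.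

## Route

Step 1
Reactants: 1 (1S,2S)-3-bromocyclohexa-3,5-diene-1,2-diol
Product: 2 acetonide (3aS,7aS)-4-bromo-2,2-dimethyl-3a,7a-dihydro-1,3-benzodioxole
Conditions: 2,2-dimethoxypropane, TsOH·H2O (cat.), acetone, 0 °C to rt
Reagents that add atoms: 2,2-dimethoxypropane, COC(C)(C)OC
Why: Acid-catalysed transketalisation of a cis-1,2-diol; the dioxolane shields the β face and prevents the free hydroxyls from directing the peracid in step 2. The diene is used at once because it dimerises on standing.

Step 2
Reactants: 2 acetonide
Product: 3 anti-epoxide of 2 (C1–C7 oxirane on the α face)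
Conditions: m-CPBA, NaHCO3, CH2Cl2, 0 °C to rt
Reagents that add atoms: 3-chloroperoxybenzoic acid, OOC(=O)c1cccc(Cl)c1
Why: Prilezhaev epoxidation; the bromine deactivates the C8=C9 alkene, so the peracid takes C1=C7, and it approaches anti to the dioxolane. This sets the C1 oxygen α and prepares C7 for substitution.

Step 3
Reactants: 3 anti-epoxide, 4 isobutyronitrile
Product: 6 bromo hydroxy nitrile (1α-OH; 7β-C(CH3)2CN), via 2-lithio-2-methylpropanenitrile 5 (not isolated)
Conditions: LiN(i-Pr)2, THF, −78 °C; then 3, −78 to 0 °C; aq. NH4Cl
Reagents that add atoms: none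
Why: SN2 opening of a vinyl epoxide by a nitrile-stabilised carbanion at the allylic carbon C7, the terminus remote from the dioxolane, with inversion; the arm is therefore β and trans to the C1 hydroxyl. The bromine on C9 blocks the conjugate (SN2′) mode, and the adduct has no acidic hydrogen next to the nitrile.

Step 4
Reactants: 6 bromo hydroxy nitrile
Product: 7 methyl hydroxy nitrile (C9–CH3)
Conditions: MeZnCl (3 equiv), Pd(PPh3)4 (5 mol%), THF, 60 °C
Reagents that add atoms: methylzinc chloride, C[Zn]Cl
Why: Negishi coupling of an alkenyl bromide (oxidative addition to zerovalent palladium, transmetalation, reductive elimination) without movement of the alkene. It is placed after step 3 because zerovalent palladium would ionise the vinyl epoxide of 3. The free hydroxyl only consumes one equivalent of the zinc reagent.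

Step 5
Reactants: 7 methyl hydroxy nitrile
Product: 10 lactol (cyclic hemiacetal between C5 and the C1 oxygen; anomer mixture), via aldimine 8 (not isolated), via hydroxy aldehyde 9 (not isolated)
Conditions: i-Bu2AlH (2.5 equiv), PhMe, −78 to −20 °C; aq. KNaC4H4O6; wet SiO2, CH2Cl2
Reagents that add atoms: water, O
Why: Hydride addition to a tertiary nitrile stops at the imine stage; hydrolysis gives the aldehyde, which closes onto the C1 hydroxyl to the trans-fused lactol, helped by the gem-dimethyl group. No ring stereocenter is touched.

Step 6
Reactants: 10 lactol
Product: 11 vinyl alcohol (7β-(2-methylbut-3-en-2-yl); 1α-OH; acetonide)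
Conditions: Ph3PCH3Br (4 equiv), KOt-Bu (3.8 equiv), THF, 0 to 50 °C
Reagents that add atoms: methyltriphenylphosphonium bromide, C[P+](c1ccccc1)(c1ccccc1)c1ccccc1.[Br-]
Why: Wittig methylenation of a lactol through its open form 9, a non-enolisable aldehyde. The vinyl group is a base-stable mask of the C5 methyl ketone.

Step 7
Reactants: 11 vinyl alcohol
Product: 12 triol (1α-OH; 10β-OH; 11β-OH)
Conditions: AcOH/H2O (4:1), 45 °C
Reagents that add atoms: none
Why: Acid hydrolysis of the dioxolane. The allylic C10–O bond is deactivated toward ionisation by the neighbouring C11 oxygen, so no allylic transposition is expected.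

Step 8
Reactants: 12 triol
Product: 13 C11 silyl ether diol (11β-OSi(t-Bu)Me2; 10β-OH; 1α-OH)
Conditions: t-BuMe2SiCl (1.05 equiv), imidazole, DMF, −20 to 0 °C
Reagents that add atoms: tert-butyldimethylsilyl chloride, CC(C)(C)[Si](C)(C)Cl
Why: Sterically governed monosilylation: C11–OH is equatorial and cis to a pseudo-axial neighbour, the arrangement that makes the 3-hydroxyl of mannopyranosides the most reactive toward bulky silyl chlorides. C10–OH is pseudo-axial and pressed against the C9 methyl group, and C1–OH is gauche to the quaternary arm carbon; arene cis-dihydrodiols are likewise monosilylated at the hydroxyl remote from the vinylic substituent.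

Step 9
Reactants: 13 C11 silyl ether diol, 14 propionyl chloride
Product: 15 C10 propionate (1α-OH free)
Conditions: pyridine, DMAP (5 mol%), CH2Cl2, −40 to −10 °C
Reagents that add atoms: none
Why: Acylation of the allylic C10 hydroxyl. C1–OH, flanked by the silyl ether and by the carbon bearing the tertiary arm, should react much more slowly, so one equivalent of 14 at low temperature should stop at the monoester.

Step 10
Reactants: 15 C10 propionate
Product: 19 hydroxy methyl ester (C8β-CH(CH3)CO2Me; C9=C10), via silyl ketene acetal 16 (not isolated), via trimethylsilyl ester 17 (not isolated), via hydroxy acid 18 (not isolated)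
Conditions: Me3SiCl, then LiN(i-Pr)2 (3 equiv), THF, −78 to 60 °C; 1 M HCl, 0 °C; then Me3SiCHN2, PhMe/MeOH, 0 °C
Reagents that add atoms: (trimethylsilyl)diazomethane, C[Si](C)(C)C=[N+]=[N-]
Why: Ireland–Claisen rearrangement: the silyl ketene acetal undergoes a suprafacial [3,3] shift, so the pseudo-axial β C10–O bond is exchanged for the C8–C2 bond on the same face, cis to the C7 arm, and the alkene moves to C9=C10. C2 forms as an epimer mixture that is used as such; the C1 hydroxyl is masked in the flask as its trimethylsilyl ether, and the acid is methylated by the diazoalkane.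

Step 11
Reactants: 19 hydroxy methyl ester
Product: 20 mesylate (1α-OSO2CH3)
Conditions: MsCl, Et3N, CH2Cl2, −10 to 0 °C
Reagents that add atoms: methanesulfonyl chloride, CS(=O)(=O)Cl
Why: Sulfonylation through sulfene, the method of choice for hindered secondary alcohols. The C1–O bond is not broken, so the leaving group stays α.

Step 12
Reactants: 20 mesylate
Product: 22 bicyclo[3.1.1]heptene ester (C2 methyl syn to the C9–C11 bridge; CO2Me anti), via potassium enolate 21 (not isolated)
Conditions: KN(SiMe3)2 (1.3 equiv), THF (0.02 M), −78 to 0 °C
Reagents that add atoms: none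
Why: KN(SiMe3)2 removes the C2 hydrogen of either epimer of 20 to give the fully substituted ester enolate 21, whose carbon displaces the C1 mesylate from the β face with inversion; this is an intramolecular SN2 enolate alkylation, the reaction type long used to close the cyclobutane of bicyclo[3.1.1]heptanes. The four-membered ring C1–C2–C8–C7 closes in the 4-exo-tet mode, with the enolate double bond outside the new ring. C1 is set by inversion of the α-sulfonate that stems from the epoxide oxygen, so the new bond is cis to the C2–C8 bond made in step 10. C2 is set by allylic 1,3-strain: whatever its geometry, the enolate has an oxygen substituent cis to C8, so C8–H must lie in the enolate plane, and of the two rotamers that bring C2 over C1 only the one with the methyl group over the C9–C11 bridge and the carboxyl carbon on the side of the C7 arm allows this; the β-silyloxy group on C11 disfavours the other rotamer further. The step needs alkylation on carbon, not on oxygen, and substitution, not elimination: in the strain-free rotamer both enolate oxygens point away from C1, which closes the six-membered O-alkylation path, and the hydrogens on C7 and C11 are syn to the leaving group, so no anti-periplanar E2 is open. The reactive sofa conformer keeps the bulky C7 arm pseudo-equatorial, and ring strain makes the closure irreversible.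

Step 13
Reactants: 22 bicyclic ester
Product: 23 primary alcohol (C3H2OH)
Conditions: i-Bu2AlH (3 equiv), CH2Cl2, −78 to 0 °C; aq. KNaC4H4O6
Reagents that add atoms: none
Why: Hydride reduction of an ester on a quaternary carbon. Full reduction followed by reoxidation is more dependable than a partial reduction, and the silyl ether and both alkenes are inert.

Step 14
Reactants: 23 primary alcohol
Product: 24 aldehyde (C3HO)
Conditions: Dess–Martin periodinane, NaHCO3, CH2Cl2, rt
Reagents that add atoms: none
Why: Mild oxidation to a non-enolisable aldehyde; no stereocenter is involved.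

Step 15
Reactants: 24 aldehyde
Product: 25 keto aldehyde (C5 methyl ketone)
Conditions: PdCl2 (15 mol%), CuCl, O2 (1 atm), DMF/H2O (7:1), rt
Reagents that add atoms: water, O
Why: Tsuji–Wacker oxidation: Markovnikov hydroxypalladation of the terminal vinyl group and β-hydride elimination give the methyl ketone. The trisubstituted C9=C10 alkene does not react, and the aldehyde has no α-hydrogen.

Step 16
Reactants: 25 keto aldehyde
Product: 27 tricyclic enone (C5=O; C3=C4), via aldol adduct 26 (not isolated)
Conditions: KOt-Bu (0.3 equiv), t-BuOH/THF, rt to 50 °C
Reagents that add atoms: none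
Why: Intramolecular aldol condensation (7-enolexo-exo-trig addition, then E1cB loss of water). The methyl ketone is the only enolisable site, so C3–C4 is the only bond that can form; dehydration erases the uncontrolled C3 carbinol of 26 and gives the enone needed for catalyst control.

Step 17
Reactants: 27 tricyclic enone
Product: 29 β-hydroxy ketone ((3R)-OH on the side of C1), via boronate 28 (not isolated)
Conditions: CuCl (5 mol%), NaOt-Bu (10 mol%), (R)-1-[(SP)-2-(diphenylphosphino)ferrocenyl]ethyldicyclohexylphosphine (6 mol%), B2pin2 (1.3 equiv), MeOH (2 equiv), THF, rt; then NaBO3·4H2O, THF/H2O, rt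
Reagents that add atoms: sodium perborate, [Na+].[O-]OB=O (oxygen at C3); bis(pinacolato)diboron, CC1(C)OB(OC1(C)C)B1OC(C)(C)C(C)(C)O1 (boron of 28 only)
Why: Copper-catalysed enantioselective conjugate borylation of a cyclic enone: the ligated boryl copper adds boron to C3, methanol protonates the copper enolate, and perborate oxidises the C–B bond with retention. C3 is set by the ligand (boron to the Re face, the one turned toward C1), because C3 lies in the near-mirror plane of the cage and the substrate adds little bias.

Step 18
Reactants: 29 β-hydroxy ketone, 30 isobutyraldehyde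
Product: 32 hydroxy isobutyrate ((3R)-isobutyrate; (5R)-OH; anti), via hemiacetal 31 (not isolated)
Conditions: SmI2 (0.3 equiv), 30 (6 equiv), THF, −10 °C
Reagents that add atoms: none
Why: Evans–Tishchenko reduction: the C3 hydroxyl adds to 30, and the samarium-bound hemiacetal delivers its hydride to C5 through a six-membered chair on the face of the C3 oxygen. The C5 hydroxyl is therefore anti to C3–O, and the C3 oxygen emerges as the isobutyrate, which differentiates the two oxygens in the same step.

Step 19
Reactants: 32 hydroxy isobutyrate
Product: 33 methacrylate (C5 ester; C11 silyl ether)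
Conditions: methacrylic anhydride (3 equiv), DMAP, Et3N, BHT (trace), CH2Cl2, rt to 35 °C
Reagents that add atoms: methacrylic anhydride, C=C(C)C(=O)OC(=O)C(C)=C
Why: DMAP-catalysed acylation of the only free hydroxyl. Migration of the C3 ester is geometrically disfavoured, since a trans-1,3-diol in this ring cannot form the bridging orthoester.

Step 20
Reactants: 33 methacrylate
Product: 34 allylic alcohol (11β-OH)
Conditions: HF·pyridine, pyridine, THF, 0 °C to rt
Reagents that add atoms: none
Why: Buffered acidic fluoride cleaves the secondary silyl ether without hydrolysing either ester or adding to the methacrylate.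

Step 21
Reactants: 34 allylic alcohol
Product: 35 target, (1R,2R,3R,5R,7S,8R)-2,6,6,9-tetramethyl-3-(2-methylpropanoyloxy)-11-oxotricyclo[5.4.0.0^{2,8}]undec-9-en-5-yl 2-methylprop-2-enoate
Conditions: Dess–Martin periodinane, NaHCO3, CH2Cl2, 0 °C to rt
Reagents that add atoms: none
Why: Oxidation of the allylic alcohol to the enone removes the C11 stereocenter and completes the target. C1 is a bridgehead and cannot epimerise.

## Compound list

1 | (1S,2S)-3-bromocyclohexa-3,5-diene-1,2-diol | O[C@H]1C=CC=C(Br)[C@H]1O | starting material
2 | (3aS,7aS)-4-bromo-2,2-dimethyl-3a,7a-dihydro-1,3-benzodioxole (C10,C11-acetonide of 1) | CC1(C)O[C@H]2C=CC=C(Br)[C@H]2O1 | intermediate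
3 | anti-epoxide of 2: 4-bromo-2,2-dimethyl-3a,5a,6a,6b-tetrahydrooxireno[e][1,3]benzodioxole, oxirane (C1–C7, α) trans to the dioxolane | CC1(C)O[C@H]2[C@@H]3O[C@@H]3C=C(Br)[C@H]2O1 | intermediate
4 | isobutyronitrile (2-methylpropanenitrile) | CC(C)C#N | starting material
5 | 2-lithio-2-methylpropanenitrile | [Li]C(C)(C)C#N | intermediate
6 | bromo hydroxy nitrile: C8=C9(Br) cyclohexene with 10β,11β-acetonide, 1α-OH and 7β-C(CH3)2CN | CC1(C)O[C@H]2[C@H](O)[C@@H](C(C)(C)C#N)C=C(Br)[C@H]2O1 | intermediate
7 | methyl hydroxy nitrile: as 6 with CH3 on C9 | CC1(C)O[C@H]2[C@H](O)[C@@H](C(C)(C)C#N)C=C(C)[C@H]2O1 | intermediate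
8 | aldimine: as 7 with C(CH3)2CH=NH | CC1(C)O[C@H]2[C@H](O)[C@@H](C(C)(C)C=N)C=C(C)[C@H]2O1 | intermediate
9 | hydroxy aldehyde: as 7 with C(CH3)2CHO | CC1(C)O[C@H]2[C@H](O)[C@@H](C(C)(C)C=O)C=C(C)[C@H]2O1 | intermediate
10 | lactol: trans-fused cyclic hemiacetal of 9 (O1–C5(OH)–C6–C7), anomer mixture | CC1(C)O[C@H]2[C@@H]3OC(O)C(C)(C)[C@H]3C=C(C)[C@H]2O1 | intermediate
11 | vinyl alcohol: C8=C9(CH3) cyclohexene with 10β,11β-acetonide, 1α-OH and 7β-(2-methylbut-3-en-2-yl) | CC1(C)O[C@H]2[C@H](O)[C@@H](C(C)(C)C=C)C=C(C)[C@H]2O1 | intermediate
12 | triol: 1α,10β,11β-trihydroxy, 7β-(2-methylbut-3-en-2-yl), C8=C9(CH3) | O[C@H]1[C@H](O)[C@@H](C(C)(C)C=C)C=C(C)[C@H]1O | intermediate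
13 | C11 silyl ether diol: as 12 with 11β-OSi(t-Bu)Me2 | CC(C)(C)[Si](C)(C)O[C@H]1[C@H](O)[C@@H](C(C)(C)C=C)C=C(C)[C@H]1O | intermediate
14 | propionyl chloride | CCC(Cl)=O | starting material
15 | C10 propionate: as 13 with 10β-OC(=O)Et, 1α-OH free | CC(C)(C)[Si](C)(C)O[C@H]1[C@H](O)[C@@H](C(C)(C)C=C)C=C(C)[C@H]1OC(=O)CC | intermediate
16 | silyl ketene acetal of 15 with 1α-OSiMe3 (either double-bond geometry) | CC(C)(C)[Si](C)(C)O[C@H]1[C@H](O[Si](C)(C)C)[C@@H](C(C)(C)C=C)C=C(C)[C@H]1OC(=CC)O[Si](C)(C)C | intermediate
17 | rearranged trimethylsilyl ester: C9=C10 cyclohexene, 8β-CH(CH3)CO2SiMe3, 7β-arm, 1α-OSiMe3, 11β-OSi(t-Bu)Me2 (C2 epimers, 2R drawn) | C[Si](C)(C)OC(=O)[C@H](C)[C@H]1C(C)=C[C@@H](O[Si](C)(C)C(C)(C)C)[C@H](O[Si](C)(C)C)[C@H]1C(C)(C)C=C | intermediate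
18 | hydroxy acid: as 17 with CO2H and 1α-OH (C2 epimers, 2R drawn) | OC(=O)[C@H](C)[C@H]1C(C)=C[C@@H](O[Si](C)(C)C(C)(C)C)[C@H](O)[C@H]1C(C)(C)C=C | intermediate
19 | hydroxy methyl ester: as 18 with CO2Me (C2 epimers, 2R drawn) | COC(=O)[C@H](C)[C@H]1C(C)=C[C@@H](O[Si](C)(C)C(C)(C)C)[C@H](O)[C@H]1C(C)(C)C=C | intermediate
20 | mesylate: as 19 with 1α-OSO2CH3 (C2 epimers, 2R drawn) | COC(=O)[C@H](C)[C@H]1C(C)=C[C@@H](O[Si](C)(C)C(C)(C)C)[C@H](OS(C)(=O)=O)[C@H]1C(C)(C)C=C | intermediate
21 | potassium ester enolate of 20 (C2 planar) | COC([O-])=C(C)[C@H]1C(C)=C[C@@H](O[Si](C)(C)C(C)(C)C)[C@H](OS(C)(=O)=O)[C@H]1C(C)(C)C=C.[K+] | intermediate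
22 | bicyclo[3.1.1]hept-9-ene ester: C2 with CH3 syn to the C9–C11 bridge and CO2Me anti, C7 arm anti, 11-OSi(t-Bu)Me2 on the side of C2 | COC(=O)[C@@]1(C)[C@@H]2[C@H](O[Si](C)(C)C(C)(C)C)C=C(C)[C@H]1[C@@H]2C(C)(C)C=C | intermediate
23 | primary alcohol: as 22 with C3H2OH | OC[C@@]1(C)[C@@H]2[C@H](O[Si](C)(C)C(C)(C)C)C=C(C)[C@H]1[C@@H]2C(C)(C)C=C | intermediate
24 | aldehyde: as 22 with C3HO | O=C[C@@]1(C)[C@@H]2[C@H](O[Si](C)(C)C(C)(C)C)C=C(C)[C@H]1[C@@H]2C(C)(C)C=C | intermediate
25 | keto aldehyde: as 24 with C6–C(=O)CH3 arm | O=C[C@@]1(C)[C@@H]2[C@H](O[Si](C)(C)C(C)(C)C)C=C(C)[C@H]1[C@@H]2C(C)(C)C(C)=O | intermediate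
26 | aldol adduct: tricyclic 3-hydroxy-5-ketone, C3 epimer mixture | O=C1CC(O)[C@@]2(C)[C@@H]3[C@H](O[Si](C)(C)C(C)(C)C)C=C(C)[C@H]2[C@@H]3C1(C)C | intermediate
27 | tricyclic enone: C5=O, C3=C4, 11-silyl ether | O=C1C=C[C@@]2(C)[C@@H]3[C@H](O[Si](C)(C)C(C)(C)C)C=C(C)[C@H]2[C@@H]3C1(C)C | intermediate
28 | β-boryl ketone: pinacolboronate at C3 (boron on the side of C1) | O=C1C[C@@H](B4OC(C)(C)C(C)(C)O4)[C@@]2(C)[C@@H]3[C@H](O[Si](C)(C)C(C)(C)C)C=C(C)[C@H]2[C@@H]3C1(C)C | intermediate
29 | β-hydroxy ketone: (3R)-OH on the side of C1, C5=O | O=C1C[C@@H](O)[C@@]2(C)[C@@H]3[C@H](O[Si](C)(C)C(C)(C)C)C=C(C)[C@H]2[C@@H]3C1(C)C | intermediate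
30 | isobutyraldehyde (2-methylpropanal) | CC(C)C=O | starting material
31 | hemiacetal of 29 with 30 at the C3 oxygen | O=C1C[C@@H](OC(O)C(C)C)[C@@]2(C)[C@@H]3[C@H](O[Si](C)(C)C(C)(C)C)C=C(C)[C@H]2[C@@H]3C1(C)C | intermediate
32 | hydroxy isobutyrate: (3R)-isobutyrate, (5R)-OH anti to it, 11-silyl ether | O[C@@H]1C[C@@H](OC(=O)C(C)C)[C@@]2(C)[C@@H]3[C@H](O[Si](C)(C)C(C)(C)C)C=C(C)[C@H]2[C@@H]3C1(C)C | intermediate
33 | methacrylate: as 32 with C5 2-methylprop-2-enoate | C=C(C)C(=O)O[C@@H]1C[C@@H](OC(=O)C(C)C)[C@@]2(C)[C@@H]3[C@H](O[Si](C)(C)C(C)(C)C)C=C(C)[C@H]2[C@@H]3C1(C)C | intermediate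
34 | allylic alcohol: as 33 with free 11-OH (on the side of C2) | C=C(C)C(=O)O[C@@H]1C[C@@H](OC(=O)C(C)C)[C@@]2(C)[C@@H]3[C@H](O)C=C(C)[C@H]2[C@@H]3C1(C)C | intermediate
35 | (1R,2R,3R,5R,7S,8R)-2,6,6,9-tetramethyl-3-(2-methylpropanoyloxy)-11-oxotricyclo[5.4.0.0^{2,8}]undec-9-en-5-yl 2-methylprop-2-enoate (CNP0214356.1) | C=C(C)C(=O)O[C@@H]1C[C@@H](OC(=O)C(C)C)[C@@]2(C)[C@@H]3C(=O)C=C(C)[C@H]2[C@@H]3C1(C)C | target

## Step count and weak points

Total step count: 21. Longest linear sequence: 21 steps (the route is fully linear from 1; compounds 4, 14 and 30 are commercial).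

**Step 12 (key step).** Carbon alkylation at a β-branched secondary sulfonate by a fully substituted enolate may be slow. Alkylation on the enolate oxygen through a six-membered transition state, or breakdown of the enolate with loss of methoxide, could then take over. The fallback sets out from hydroxy acid 18, extracted after the rearrangement of step 10 and not esterified. MsCl and Et3N at −20 °C, followed by aqueous NaHCO3 to hydrolyse the mixed anhydride, give mesyloxy acid F1, which is used cold because its carboxylate can lactonise onto C1. Two equivalents of LiN(i-Pr)2 at −78 °C turn F1 into the carboxylate enediolate, a dianion that reacts on carbon and is much more nucleophilic than the ester enolate. It closes the same C1–C2 bond under the same allylic-strain control to give bicyclic acid F2. LiAlH4 reduces F2 to alcohol 23, where the route is rejoined.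

**Step 3.** The hindered tertiary nitrile anion may act as a base on the vinyl epoxide (isomerisation to a dienol and aromatisation), or regiocontrol of the opening may be incomplete. The fallback sets out from 3 and uses a less basic, Lewis-acid-assisted nucleophile: the lithium enolate of methyl isobutyrate is transmetalated with Et2AlCl, and the aluminium enolate opens the epoxide at C7 to give bromo hydroxy ester F3. Negishi methylation as in step 4 gives methyl hydroxy ester F4, and i-Bu2AlH at −78 °C reduces the ester to the aldehyde level, which closes to lactol 10.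

**Step 8 (and the selectivity of step 9).** Site selection among three secondary hydroxyls may be incomplete: silylation at C10 or C1, or over-acylation in step 9. The fallback sets out from triol 12 and replaces steric selection by stereoelectronic control. Trimethyl orthopropionate with a trace of camphorsulfonic acid forms the cyclic orthoester F5 on the cis-diol (C10/C11). Dilute aqueous acetic acid opens it to the ester of the pseudo-axial oxygen, C10 propionate diol F6, following the known preference of cis-fused orthoesters on six-membered rings to give the axial ester. t-BuMe2SiOTf and 2,6-lutidine at −78 °C then silylate C11–OH ahead of the hindered C1–OH without acyl migration, giving 15.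

**Step 17.** The boryl copper addition at C3 may be slow or weakly face-selective, because C3 is flanked by the quaternary C2 and the substrate offers the catalyst little to read. The fallback sets out from keto aldehyde 25: kinetic intramolecular aldol addition with LiN(SiMe3)2 at −78 °C, without dehydration, gives 29 together with its C3 epimer F7. The two are diastereomers and can be separated by chromatography; F7 is returned to the mixture by retro-aldol and re-aldol equilibration with catalytic KOt-Bu. The route is rejoined at 29.

**Step 18.** Hemiacetal formation and hydride transfer at a doubly neopentyl site may be sluggish, and the Lewis acidic trivalent samarium alkoxide may trigger retro-aldol opening of 29. The fallback sets out from 29: isobutyric anhydride with catalytic Sc(OTf)3 at −20 °C (acid catalysis avoids E1cB loss of the acyloxy group) gives keto isobutyrate F8. Reduction with (S)-2-methyl-CBS-oxazaborolidine and BH3·SMe2 then sets C5 under reagent control, with C6 as the large and C4 as the small substituent, to give 32.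

## Further compounds

F1 | step 12 | mesyloxy acid: as 20 with CO2H in place of CO2Me (C2 epimers, 2R drawn) | OC(=O)[C@H](C)[C@H]1C(C)=C[C@@H](O[Si](C)(C)C(C)(C)C)[C@H](OS(C)(=O)=O)[C@H]1C(C)(C)C=C
F2 | step 12 | bicyclic acid: as 22 with CO2H in place of CO2Me | OC(=O)[C@@]1(C)[C@@H]2[C@H](O[Si](C)(C)C(C)(C)C)C=C(C)[C@H]1[C@@H]2C(C)(C)C=C
F3 | step 3 | bromo hydroxy ester: as 6 with C(CH3)2CO2Me in place of C(CH3)2CN | CC1(C)O[C@H]2[C@H](O)[C@@H](C(C)(C)C(=O)OC)C=C(Br)[C@H]2O1
F4 | step 3 | methyl hydroxy ester: as F3 with CH3 on C9 | CC1(C)O[C@H]2[C@H](O)[C@@H](C(C)(C)C(=O)OC)C=C(C)[C@H]2O1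
F5 | step 8 | cyclic orthoester of 12: 2-ethyl-2-methoxy-1,3-dioxolane on O10/O11, 1α-OH free | CCC1(OC)O[C@H]2[C@H](O)[C@@H](C(C)(C)C=C)C=C(C)[C@H]2O1
F6 | step 8 | C10 propionate diol: 10β-OC(=O)Et, 11β-OH, 1α-OH | O[C@H]1[C@H](O)[C@@H](C(C)(C)C=C)C=C(C)[C@H]1OC(=O)CC
F7 | step 17 | C3 epimer of 29 ((3S)-OH on the side of C8) | O=C1C[C@H](O)[C@@]2(C)[C@@H]3[C@H](O[Si](C)(C)C(C)(C)C)C=C(C)[C@H]2[C@@H]3C1(C)C
F8 | step 18 | keto isobutyrate: 29 acylated at the C3 oxygen | O=C1C[C@@H](OC(=O)C(C)C)[C@@]2(C)[C@@H]3[C@H](O[Si](C)(C)C(C)(C)C)C=C(C)[C@H]2[C@@H]3C1(C)C
A1 | alternative 1 | (2E,6E)-farnesyl diphosphate | CC(C)=CCC/C(C)=C/CC/C(C)=C/COP(O)(=O)OP(O)(O)=O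
A2 | alternative 1 | α-longipinene | C1CC[C@@]2(C)[C@@H]3CC=C(C)[C@H]2[C@@H]3C1(C)C
A3 | alternative 2 | 3-methyl-3-[(tert-butyldiphenylsilyloxy)methyl]cyclobutanone | CC1(CO[Si](c2ccccc2)(c2ccccc2)C(C)(C)C)CC(=O)C1
A4 | alternative 2 | (E)-crotonoyl chloride | C/C=C/C(Cl)=O
A5 | alternative 2 | bicyclo[3.1.1]heptane-2,6-dione with C2 methyl and silyloxymethyl groups | CC(C)(C)[Si](c1ccccc1)(c1ccccc1)OC[C@@]2(C)[C@@H]3C(=O)C[C@@H](C)[C@H]2C3=O
A6 | alternative 3 | aldoxime: bicyclic enone with vinyl and methyl on C2 and C(CH3)2CH=NOH on C7 | C=C[C@@]1(C)[C@@H]2C(=O)C=C(C)[C@H]1[C@@H]2C(C)(C)C=NO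
A7 | alternative 3 | nitrile oxide derived from A6 | C=C[C@@]1(C)[C@@H]2C(=O)C=C(C)[C@H]1[C@@H]2C(C)(C)C#[N+][O-]
A8 | alternative 3 | isoxazoline-fused tricyclic enone | O1N=C2C[C@@H]1[C@@]3(C)[C@@H]4C(=O)C=C(C)[C@H]3[C@@H]4C2(C)C
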